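## Analysis of the target

Longipinane numbering is used throughout: ketone C1, alkene C2=C3 with a methyl group on C3, cyclobutane C4–C5–C11–C10 with a methyl group on C10, gem-dimethyl carbon C6, angelate carbon C7, tiglate carbon C8 and methylene C9. The C15 core of target 20 is a cyclobutane with both diagonals bridged. C4 and C11 are joined by the enone unit C3=C2–C1(=O), which gives a verbenone-like bicyclo[3.1.1]heptenone, and C5 and C10 are joined on the opposite face by the chain C6–C7–C8–C9, which gives the seven-membered rings. Four of the six stereocentres sit on the cyclobutane (4R,5S,10R,11R) and are locked to one another by the two bridges, so they amount to one decision, the absolute sense of the cage; C7 (S) and C8 (S) carry a trans-diol diester with O7 on the side of C4 (called β below) and O8 on the side of C11 (called α below). Apart from the difference between C1=O and C3–CH3, the cage has a mirror plane through C5, C10 and the four-carbon bridge, so the two faces of this bridge look almost alike to a reagent; C7 and C9, each next to a quaternary carbon, are also hard to tell apart. The sensitive groups are the (Z)-angelate (it drifts to the (E)-tiglate with nucleophilic catalysts, acid, heat or light), the vicinal esters (they can migrate while one hydroxyl is free) and the strained cyclobutane-fused enone (it rearranges with strong acid or ultraviolet light and is deprotonated at the C3 methyl by strong base). The difficulty lies in the cage, with two quaternary carbons and four contiguous ring stereocentres, and in bringing two oxygen atoms to unactivated, flanked methylene groups. The strategy rests on the fact that the fifteen skeletal carbons are an unbroken farnesyl chain (farnesyl C1 to C11 = C5, C4, C3, C2, C1, C11, C10, C9, C8, C7, C6) folded in the himachalane manner, so only three C–C bonds (C5–C6, C5–C11, C4–C10) separate the tricycle from an acyclic C15 diphosphate.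

## Retrosynthetic reasoning

**Acyl–O7 bond.** Target 20 is opened first at the acyl–oxygen bond of the C7 ester, which leads to hydroxy tiglate 17 and angelic acid 18. The Z-ester is the most fragile group, so it should meet no further reagent. The price is that the last acylation takes place at a neopentyl carbinol. It has to proceed without Z-to-E drift and without moving the neighbouring tiglate.

**Acyl–O8 bond.** Cutting the tiglate of 17 gives trans-diol 14 and tiglic acid 15. The two hydroxyls differ in their surroundings, since O8 lies beside the methylene C9 and O7 lies beside the gem-dimethyl carbon C6. One equivalent of an activated acid should therefore find O8, and no protecting group is needed.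

**C7–O bond.** Diol 14 is traced back to the 8α-alcohol 13 by exchanging the C7–O bond for a C–H bond. No functional group of the cage lies within reach of C7, and small reagents cannot reliably tell C7 from C9 or one face of the bridge from the other. The forward reaction is therefore given to the shaped pocket of a cytochrome P450 monooxygenase. It has to replace the β-hydrogen of C7 with retention.

**C8–O bond.** In the same way 13 goes back to enone 12. C8 is the methylene farthest from the enone and the only one without a quaternary neighbour, so intrinsic reactivity and enzyme control point the same way. For that reason this hydroxylation comes first.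

**C1=O.** Enone 12 is simplified to α-longipinene 10 by removing the carbonyl oxygen. In the forward sense the allylic oxidation precedes the hydroxylations. It consumes the weakest C–H bonds, makes the alkene electron-poor and gives the oxygenases a polar anchor.

**C5–C6, C5–C11 and C4–C10.** All three ring-forming bonds of 10 are cut at once, which unfolds the cage to (2E,6E)-farnesyl diphosphate 4. Read backwards:
- Cation 9 opens at C4–C10 to the bicyclic cation 8.
- Cation 8 opens at C5–C11 to the macrocyclic allyl cation 7.
- Cation 7 is linked by a hydride shift to cation 6.
- Cation 6 opens at C5–C6 to the acyclic cation 5.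

No other set of cuts removes three rings and four stereocentres while leaving a linear chain that is the natural substrate of a known enzyme. The forward reaction has to impose one fold and one exit on a cation with many options.

**C5–O(P) bond.** Diphosphate 4 is taken back to farnesyl chloride 3 and then to (2E,6E)-farnesol 1. These two substitutions at a primary allylic carbon touch neither alkene geometry, so the precursor of the key step is reached by routine chemistry.

## Alternatives that were turned down

**Alternative 1:** The C5–C11 bond is traced back, through a 1,2-shift, to a C1–C5 bond of a norbornene. That norbornene is then opened at C1–C11 and C4–C10 as a Diels–Alder adduct.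

Forward key step: the precursor is the 5-alkyl-1-silyloxy-3-methylcyclopentadiene A1. Its C6–C9 tether carries the trans-diol as an acetonide and ends in an (E)-alkenylboronate. A1 would cyclise to the tricyclic silyloxynorbornene A2. After exchange of the endo boronate for a leaving group, C5 would migrate from C1 to C11 while the silyl ether collapses to the C1 ketone.

In its favour:
- C1, C7 and C8 carry their oxygen from the start, so no C–H oxidation is needed. On this point the plan is clearly stronger than the chosen one.
- The alkene geometry is translated stereospecifically into C10 and C11.
- An endo leaving group is antiperiplanar to the C1–C5 bond.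

Against it:
- 5-Alkylcyclopentadienes equilibrate by 1,5-hydrogen shifts under mild conditions. A trisubstituted, electronically unactivated alkenylboronate that must create quaternary C10 and a seven-membered ring beside neopentyl C6 needs heat, so the diene should scramble before it reacts.
- The shift runs uphill in ring strain (norbornyl to pinyl). It competes with migration of the vinylic carbon C2 and with fragmentation.
- A1 is itself a long multistep target with one labile stereocentre.

The chosen strategy offers in exchange all three rings and the four cage stereocentres in one step, from a compound two steps away from a commodity alcohol.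

**Alternative 2:** The cyclobutane is cut at C5–C11 and C4–C10 as the adduct of a ketene and an alkene, after the seven-membered ring has been dismantled at C5–C6 and C7=C8.

Forward key step: triethylamine would take the trienoyl chloride A3 by γ-deprotonation to the (Z)-vinylketene A4. The C4=C5 unit of A4 adds in the crossed sense to the C10=C11 alkene and gives the bicyclo[3.1.1]heptenone A5. In A5, C5 is the cyclobutanone carbonyl, an allyl group sits on C10 and a silyl ether on C1.

In its favour:
- The polarity is matched. The electrophilic ketene carbon C5 bonds to the less substituted C11 while charge builds at tertiary C10.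
- The (E)-alkene geometry is carried into C10, the reagents are cheap and no enzyme is needed.
- A later ring-closing metathesis would leave a C7=C8 alkene. That is a regiochemically unambiguous handle for both oxygen atoms, which the chosen route lacks.

Against it:
- C5 arrives as a carbonyl although the target has a hydrogen and a bond to quaternary C6 there. A tertiary carbon nucleophile must add to a cyclobutanone flanked by two bridgeheads.
- The resulting tertiary alcohol must then be removed with control of C5, next to a ring that opens readily through cations or radicals.
- A5 is a β,γ-unsaturated cyclobutanone and is prone to 1,3-acyl shift.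
- The metathesis joins a neopentyl vinyl group, and the face problem of the bridge remains.

The step count would be roughly double that of the chosen route, which forms C5–C6 within the same event as the cyclobutane.

**Alternative 3:** The enone ring is cut at C2=C3 as an aldol condensation. This uncovers the mirror plane of the bicyclo[4.1.1]octene, and the precursor is the meso-diketone A6 with acetyl groups on C4 and C11.

Forward key step: a chiral primary amine would turn one of the two enantiotopic acetyl groups (that on C11) into an enamine. Its carbon C2 attacks the other acetyl carbonyl C3, and dehydration gives longipina-2,7-dien-1-one A7.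

In its favour:
- The plan uses the hidden symmetry and sets the absolute sense of all four cage centres with a small catalyst.
- It makes the enone without an allylic oxidation.
- It delivers the C7=C8 alkene, from which both oxygen atoms can be introduced without C–H functionalisation. Here it is stronger than the chosen route.

Against it:
- The problem is only moved. A6 still contains the cyclobutane with its four stereocentres, both quaternary carbons and the bridging seven-membered ring, and no short access to it is evident.
- The aldol has to close a strained bicyclo[3.1.1] ring across the cyclobutane diagonal in a reversible reaction.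
- The acetyl-bearing carbons can epimerise under amine catalysis to an arrangement that cannot cyclise.
- After A7 the two alkene faces are nearly equivalent, so the trans-diol needs a second external source of control.

The chosen strategy meets the same face problem. It answers that problem with enzyme pockets, and it reaches the cage in three steps instead of leaving it unsolved.

Key step: step 3

Assumption: hydrocarbon 10 as drawn has the descriptors (1R,2S,7R,8R), taken here to be those of the dextrorotatory α-longipinene of conifer oleoresins. The synthase is chosen from that series, and its product is checked against an authentic sample by enantioselective gas chromatography before scale-up.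

## Route

Step 1
Reactants: 1 (2E,6E)-farnesol
Product: 3 (2E,6E)-farnesyl chloride, via farnesyloxydimethylsulfonium chloride 2 (not isolated)
Conditions: NCS, Me2S, CH2Cl2, −40 to 0 °C
Reagents that add atoms: N-chlorosuccinimide, O=C1CCC(=O)N1Cl
Why: Corey–Kim-type chlorination: the alcohol attacks the sulfonium species made from NCS and Me2S, and chloride displaces dimethyl sulfoxide from 2 by SN2 at the primary allylic carbon. The cold, neutral conditions avoid allylic transposition and E/Z scrambling, so both alkene geometries are kept.

Step 2
Reactants: 3 (2E,6E)-farnesyl chloride
Product: 4 (2E,6E)-farnesyl diphosphate (handled as the trisammonium salt, drawn as the acid)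
Conditions: (n-Bu4N)3HP2O7, MeCN, rt; Dowex 50W-X8 (NH4+ form), aq. NH4HCO3; cellulose chromatography
Reagents that add atoms: tris(tetrabutylammonium) hydrogen diphosphate, CCCC[N+](CCCC)(CCCC)CCCC.CCCC[N+](CCCC)(CCCC)CCCC.CCCC[N+](CCCC)(CCCC)CCCC.OP(=O)([O-])OP(=O)([O-])[O-]
Why: SN2 displacement of a primary allylic chloride by the poorly solvated diphosphate anion in a dipolar aprotic solvent, the standard synthesis of allylic diphosphates. Ion exchange gives the water-soluble ammonium salt that the enzyme accepts; no stereocentre is formed and the alkene geometries are untouched.

Step 3
Reactants: 4 (2E,6E)-farnesyl diphosphate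
Product: 10 α-longipinene, (1R,2S,7R,8R)-2,6,6,9-tetramethyltricyclo[5.4.0.0(2,8)]undec-9-ene (longipinane numbering 4R,5R,10S,11R), via cisoid farnesyl cation 5 (not isolated), via humulyl cation 6 (not isolated), via allylic humulyl cation 7 (not isolated), via cis-himachalyl cation 8 (not isolated), via longipinyl cation 9 (not isolated)
Conditions: recombinant α-longipinene synthase (His6-tagged, from E. coli), MgCl2 (10 mM), HEPES (50 mM, pH 7.5), DTT, 10% glycerol, pentane overlay, 30 °C
Reagents that add atoms: none
Why: The class 1 synthase binds the diphosphate of 4 through three Mg2+ ions on its aspartate-rich motifs and ionises the C5–O bond; brief recapture of diphosphate at C3 permits rotation about C3–C4, and re-ionisation gives the cisoid cation 5. The distal C6=C7 alkene adds to C5 through C6 (C5–C6, an 11-endo and formally anti-Markovnikov macrocyclisation) to give 6, and the secondary charge at C7 is removed at once by a 1,3-hydride shift from C5, which gives allyl cation 7. The C10=C11 alkene adds to C5 through C11 (C5–C11, transannular, 6-exo for the new cyclohexene, the rest of the macrocycle becoming the seven-membered ring) to give the cis-fused tertiary cation 8. The C3=C4 alkene adds to C10 through C4 (C4–C10, 4-exo for the cyclobutane and 6-endo for the second six-membered ring) to give tertiary cation 9, and the bound diphosphate takes a proton from C2. This is a known enzymatic reaction, the conversion of 4 into 10 by conifer α-longipinene synthases and by engineered variants of γ-humulene synthase, within the general type of class 1 cation–olefin cyclisation. C5 and C11 are set in the 1,6-closure by the faces of the allyl cation and of the C10=C11 alkene that the pocket holds against each other, that is by the helical sense of the bound chain; C4 and C10 are then set by the ring frame, because on the cis-fused bicycle C4 can reach only one face of the C10 cation. The step needs product selectivity among many cation fates: 1,10- instead of 1,11-closure, C3–C10 closure toward the longifolane series, early proton loss to himachalenes, loss of a C3-methyl proton to the exocyclic isomer, and capture by water. The substrate contributes three trisubstituted alkenes spaced so that, after the hydride shift, each closure ends on an allylic or tertiary cation, and a (6E) geometry that fits the humulyl fold; the remaining choice is made by the dry, aromatic-lined pocket and by the position of the diphosphate as base.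

Step 4
Reactants: 10 α-longipinene
Product: 12 (4R,5S,10R,11R)-longipin-2-en-1-one, via 1-tert-butylperoxylongipin-2-ene 11 (not isolated)
Conditions: Rh2(cap)4 [dirhodium tetrakis(caprolactamate), 1 mol %], t-BuOOH (5 equiv), K2CO3 (0.5 equiv), CH2Cl2, rt
Reagents that add atoms: tert-butyl hydroperoxide, CC(C)(C)OO
Why: Radical allylic oxidation of the α-pinene-to-verbenone type: tert-butylperoxyl radicals abstract hydrogen from the only allylic methylene (C1), the allyl radical is capped at its less hindered terminus C1 on the face of C5, away from the C10 methyl, to give 11, and base-induced loss of tert-butanol gives the enone. C4–H is a strained bridgehead C–H that cannot align with the π system and the C3 methyl has stronger primary C–H bonds; no cage stereocentre is touched.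

Step 5
Reactants: 12 longipin-2-en-1-one
Product: 13 (4R,5S,8R,10R,11R)-8-hydroxylongipin-2-en-1-one (8α-hydroxyl, on the side of C11)
Conditions: evolved CYP102A1 (P450 BM3) variant selective for C8, NADP+ (cat.), glucose dehydrogenase, D-glucose, catalase, air, K2HPO4/KH2PO4 buffer pH 8.0, 2% EtOH, 25 °C
Reagents that add atoms: dioxygen, O=O
Why: Proposed new method: no hydroxylase is known for the longipinane cage, so a CYP102A1 variant has to be evolved (saturation of the residues lining the substrate channel, GC–MS screening); the oxoiron porphyrin radical cation abstracts the α-hydrogen of C8 and the hydroxyl rebounds to the same face, so the new stereocentre (8R) is set with retention by the pose of 12 in the pocket. C8 is also the intrinsically favoured site, farthest from the electron-withdrawing enone and the only ring methylene without a quaternary neighbour. The closest known reaction type is the late-stage hydroxylation of unactivated methylene groups of sesquiterpenoid and diterpenoid ketones and lactones by engineered CYP102A1 variants.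

Step 6
Reactants: 13 8α-hydroxylongipin-2-en-1-one
Product: 14 (4R,5S,7S,8S,10R,11R)-7,8-dihydroxylongipin-2-en-1-one (7β,8α-trans-diol)
Conditions: second evolved CYP102A1 variant selective for C7, NADP+ (cat.), glucose dehydrogenase, D-glucose, catalase, air, K2HPO4/KH2PO4 buffer pH 8.0, 2% EtOH, 25 °C
Reagents that add atoms: dioxygen, O=O
Why: Proposed new method: a second variant has to be evolved that places the neopentyl β-hydrogen of C7 over the oxoiron centre, with the 8-hydroxyl as a hydrogen-bond anchor; abstraction and rebound with retention set 7S, and the pocket, not the nearly symmetric cage, chooses C7 over C9 and the β over the α face. The closest known reaction types are the consecutive P450 hydroxylations that build vicinal diols in terpenoid biosynthesis and the hydroxylation of terpenoid alcohols by engineered CYP102A1 variants.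

Step 7
Reactants: 14 7β,8α-dihydroxylongipin-2-en-1-one; 15 tiglic acid
Product: 17 (4R,5S,7S,8S,10R,11R)-7-hydroxy-8-tigloyloxylongipin-2-en-1-one, via tiglic 2,4,6-trichlorobenzoic anhydride 16 (not isolated)
Conditions: 15 (1.1 equiv), 2,4,6-Cl3C6H2COCl, Et3N, THF, 0 °C; then 14, DMAP (0.2 equiv), toluene, 0 °C
Reagents that add atoms: none
Why: Yamaguchi esterification; O8 lies beside the methylene C9 whereas O7 is neopentyl beside the gem-dimethyl carbon C6, so about one equivalent of 16 at low temperature should acylate O8. The (E)-tiglate is the stable isomer and tolerates DMAP, and both C–O bonds of the diol stay intact, so C7 and C8 keep their configuration.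

Step 8
Reactants: 17 7β-hydroxy-8α-tigloyloxylongipin-2-en-1-one; 18 angelic acid
Product: 20 (4R,5S,7S,8S,10R,11R)-7-angeloyloxy-8-tigloyloxylongipin-2-en-1-one (target), via angelic 2,4,6-trichlorobenzoic anhydride 19 (not isolated)
Conditions: 18 (4 equiv), 2,4,6-Cl3C6H2COCl, Et3N, toluene, rt; then 17, 80 °C, dark, no DMAP
Reagents that add atoms: none
Why: Mixed-anhydride angeloylation without a nucleophilic catalyst, the established way to make angelates of hindered secondary alcohols: the shielded trichlorobenzoyl carbonyl directs the alcohol to the angeloyl carbonyl. Pyridine-type catalysts are left out because their conjugate addition–elimination turns angelate into tiglate. The step is last so that the Z-ester meets no further reagent.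

## Compound list

1 | (2E,6E)-farnesol | CC(C)=CCC/C(C)=C/CC/C(C)=C/CO | starting material
2 | (2E,6E)-farnesyloxydimethylsulfonium chloride | CC(C)=CCC/C(C)=C/CC/C(C)=C/CO[S+](C)C.[Cl-] | intermediate
3 | (2E,6E)-farnesyl chloride | CC(C)=CCC/C(C)=C/CC/C(C)=C/CCl | intermediate
4 | (2E,6E)-farnesyl diphosphate (acid form drawn, used as trisammonium salt) | CC(C)=CCC/C(C)=C/CC/C(C)=C/COP(=O)(O)OP(=O)(O)O | intermediate
5 | cisoid (2Z,6E)-farnesyl (nerolidyl) cation | CC(C)=CCC/C(C)=C/CC/C(C)=C\[CH2+] | intermediate
6 | (2Z,6E)-humulyl cation, charge at C7 | CC1(C)C/C=C(C)\CC/C=C(C)/CC[CH+]1 | intermediate
7 | allylic (2Z,6E)-humulyl cation, charge shared by C5 and C3 | CC1(C)[CH+]/C=C(C)\CC/C=C(C)/CCC1 | intermediate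
8 | cis-himachalyl cation, charge at C10 | C1CC[C+](C)[C@@H]2CCC(C)=C[C@@H]2C1(C)C | intermediate
9 | longipinyl cation, charge at C3 | C1CC[C@@]2(C)[C@@H]3CC[C+](C)[C@H]2[C@@H]3C1(C)C | intermediate
10 | α-longipinene, (1R,2S,7R,8R) | C1CC[C@@]2(C)[C@@H]3CC=C(C)[C@H]2[C@@H]3C1(C)C | intermediate
11 | (1S)-1-(tert-butylperoxy)longipin-2-ene, peroxy group on the side of C5 | C1CC[C@@]2(C)[C@@H]3[C@@H](OOC(C)(C)C)C=C(C)[C@H]2[C@@H]3C1(C)C | intermediate
12 | (4R,5S,10R,11R)-longipin-2-en-1-one | C1CC[C@@]2(C)[C@@H]3C(=O)C=C(C)[C@H]2[C@@H]3C1(C)C | intermediate
13 | (4R,5S,8R,10R,11R)-8-hydroxylongipin-2-en-1-one | C1[C@@H](O)C[C@@]2(C)[C@@H]3C(=O)C=C(C)[C@H]2[C@@H]3C1(C)C | intermediate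
14 | (4R,5S,7S,8S,10R,11R)-7,8-dihydroxylongipin-2-en-1-one | O[C@@H]1[C@@H](O)C[C@@]2(C)[C@@H]3C(=O)C=C(C)[C@H]2[C@@H]3C1(C)C | intermediate
15 | tiglic acid, (E)-2-methylbut-2-enoic acid | C/C=C(\C)C(=O)O | starting material
16 | tiglic 2,4,6-trichlorobenzoic anhydride | C/C=C(\C)C(=O)OC(=O)c1c(Cl)cc(Cl)cc1Cl | intermediate
17 | (4R,5S,7S,8S,10R,11R)-7-hydroxy-8-tigloyloxylongipin-2-en-1-one | O[C@@H]1[C@@H](OC(=O)/C(C)=C/C)C[C@@]2(C)[C@@H]3C(=O)C=C(C)[C@H]2[C@@H]3C1(C)C | intermediate
18 | angelic acid, (Z)-2-methylbut-2-enoic acid | C/C=C(/C)C(=O)O | starting material
19 | angelic 2,4,6-trichlorobenzoic anhydride | C/C=C(/C)C(=O)OC(=O)c1c(Cl)cc(Cl)cc1Cl | intermediate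
20 | (4R,5S,7S,8S,10R,11R)-7-angeloyloxy-8-tigloyloxylongipin-2-en-1-one | C/C=C(/C)C(=O)O[C@@H]1[C@@H](OC(=O)/C(C)=C/C)C[C@@]2(C)[C@@H]3C(=O)C=C(C)[C@H]2[C@@H]3C1(C)C | target

## Step count and least certain steps

Total step count: 8. Longest linear sequence: 8 steps (1 → 3 → 4 → 10 → 12 → 13 → 14 → 17 → 20). Acids 15 and 18 are bought.

**Step 5 (Proposed new method).**
- Risk: the most probable failure is lack of site fidelity in the evolving enzyme. Oxygen may be spread over C8, C9, C7 and the methyl groups, be delivered to the wrong face, or be carried on from the alcohol to the ketone stage, and the evolution campaign may not converge.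
- Fallback: it sets out from 12 and comes back at 13, using known chemistry. Quinuclidine-mediated anodic oxidation under O2 (quinuclidine, Me4NBF4, HFIP, MeCN, carbon anode, Ni cathode) works by hydrogen-atom transfer. It picks the most electron-rich and least hindered methylene, here C8, and transfers no oxygen to the electron-poor alkene. It should give longipin-2-ene-1,8-dione F1.
- A ketoreductase chosen from a commercial panel (NADP+, i-PrOH, buffer) then reduces the saturated C8 ketone beside the enone. With the right enzyme it delivers hydride to the β face, which gives 13.

**Step 6 (Proposed new method).**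
- Risk: the most probable failure is oxidation of the weaker carbinol C–H at C8 instead of the hindered C7–H. Hydroxylation at C9, which resembles C7, and poor turnover on the more polar substrate are further risks.
- Fallback: it sets out from 13 and comes back at 17, so step 7 is saved. MsCl and Et3N convert 13 into the 8α-mesylate F2.
- DBU in hot toluene then effects E2 elimination. Because C6 and C10 are quaternary, only two alkenes can form, longipina-2,7-dien-1-one F3 (identical with A7) and longipina-2,8-dien-1-one F4. No bias between them can be promised, and they are separated on AgNO3-impregnated silica.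
- mCPBA (NaHCO3, CH2Cl2, 0 °C) attacks only the isolated alkene of F3. It should give the 7β,8β-epoxide F5 and the 7α,8α-epoxide F6, diastereomers that can be separated by chromatography.
- Heating F5 with tiglic acid 15 and Cs2CO3 in DMF opens the epoxide by SN2 attack of the carboxylate at C8 (C7 is neopentyl) from the α side. This sets 8α-O-tigloyl and leaves 7β-OH, that is 17.
- The fallback pays with two separations, but every reaction in it is of a known type.

**Step 3 (key step).**
- Risk: the most probable failure is low product fidelity. The cation cascade may leak toward the longifolane and himachalane series or toward the exocyclic alkene isomer. Further risks are an enzyme of the wrong enantiomeric series, slow turnover, product inhibition and Mg2+-promoted solvolysis of 4 in the buffer.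
- Fallback: the isolated-enzyme format is abandoned. The synthase gene is expressed in a Saccharomyces cerevisiae or Escherichia coli strain with an amplified mevalonate pathway, in which 4 is formed from sugar and consumed inside the cell.
- The hydrocarbons are trapped in a dodecane overlay and distilled, and 10 is separated from isomeric sesquiterpenes on AgNO3-impregnated silica.
- This fallback sets out from 4 (now generated in the cell instead of from 3) and comes back at 10. It makes no new compound.

**Step 8.**
- Risk: the most probable failures are Z-to-E isomerisation during a slow acylation of the neopentyl carbinol at 80 °C, and migration of the tigloyl group from O8 to O7 before the angeloyl group arrives.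
- Fallback: it sets out from 17 and comes back at 20. It builds the Z-alkene on the substrate instead of transferring it.
- Compound 17 is esterified with 2-[bis(2,2,2-trifluoroethoxy)phosphoryl]propanoic acid (DCC, DMAP, CH2Cl2; harmless here because no alkene geometry is at stake). This gives the 7-O-phosphonopropionate F7, a mixture of epimers at the phosphorus-bearing carbon that is of no consequence.
- KN(SiMe3)2 and 18-crown-6 in THF at −78 °C, then acetaldehyde, effect a Still–Gennari olefination. It is Z-selective for α-methyl phosphonates and gives the angelate.

**Step 4.**
- Risk: the most probable failures are capture of the allyl radical at the tertiary terminus C3, attack on the C3 methyl, fragmentation of the cyclobutane from the radical, and over-oxidation.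
- Fallback: it sets out from 10 and comes back at 12, replacing the radical chain by two-electron chemistry known from the pinene series.
- Pb(OAc)4 in warm benzene, followed by equilibration in acetic acid, should give longipin-2-en-1-yl acetate F8 (acetoxy group on the side of C5).
- K2CO3 in MeOH gives longipin-2-en-1-ol F9, and MnO2 in CH2Cl2 oxidises the allylic alcohol to 12.

## Further compounds

F1 | step 5 | (4R,5S,10R,11R)-longipin-2-ene-1,8-dione | C1C(=O)C[C@@]2(C)[C@@H]3C(=O)C=C(C)[C@H]2[C@@H]3C1(C)C
F2 | step 6 | (8R)-8-methanesulfonyloxylongipin-2-en-1-one (8α-mesylate) | C1[C@@H](OS(C)(=O)=O)C[C@@]2(C)[C@@H]3C(=O)C=C(C)[C@H]2[C@@H]3C1(C)C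
F3 | step 6 | longipina-2,7-dien-1-one | C1=CC[C@@]2(C)[C@@H]3C(=O)C=C(C)[C@H]2[C@@H]3C1(C)C
F4 | step 6 | longipina-2,8-dien-1-one | C1C=C[C@@]2(C)[C@@H]3C(=O)C=C(C)[C@H]2[C@@H]3C1(C)C
F5 | step 6 | (7S,8R)-7,8-epoxylongipin-2-en-1-one (7β,8β-epoxide) | O1[C@@H]2[C@H]1C[C@@]3(C)[C@@H]4C(=O)C=C(C)[C@H]3[C@@H]4C2(C)C
F6 | step 6 | (7R,8S)-7,8-epoxylongipin-2-en-1-one (7α,8α-epoxide) | O1[C@H]2[C@@H]1C[C@@]3(C)[C@@H]4C(=O)C=C(C)[C@H]3[C@@H]4C2(C)C
F0 | step 3 | none | none
F7 | step 8 | 7β-{2-[bis(2,2,2-trifluoroethoxy)phosphoryl]propanoyloxy}-8α-tigloyloxylongipin-2-en-1-one (epimers at the phosphorus-bearing carbon) | CC(P(=O)(OCC(F)(F)F)OCC(F)(F)F)C(=O)O[C@@H]1[C@@H](OC(=O)/C(C)=C/C)C[C@@]2(C)[C@@H]3C(=O)C=C(C)[C@H]2[C@@H]3C1(C)C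
F8 | step 4 | (1S)-longipin-2-en-1-yl acetate, acetoxy group on the side of C5 | C1CC[C@@]2(C)[C@@H]3[C@@H](OC(C)=O)C=C(C)[C@H]2[C@@H]3C1(C)C
F9 | step 4 | (1S)-longipin-2-en-1-ol, hydroxyl on the side of C5 | C1CC[C@@]2(C)[C@@H]3[C@@H](O)C=C(C)[C@H]2[C@@H]3C1(C)C
A1 | alternative 1 | 5-alkyl-1-(tert-butyldimethylsilyloxy)-3-methylcyclopenta-1,3-diene with gem-dimethyl, acetonide-protected trans-diol tether ending in an (E)-alkenyl pinacol boronate | CC1(C)O[C@H]([C@@H](O1)C/C(C)=C/B2OC(C)(C)C(C)(C)O2)C(C)(C)[C@H]3C=C(C)C=C3O[Si](C)(C)C(C)(C)C
A2 | alternative 1 | tricyclic 1-silyloxynorbornene with endo pinacol boronate at C11 | CC1(C)O[C@@H]2[C@@H](O1)C[C@@]3(C)[C@H](B4OC(C)(C)C(C)(C)O4)[C@]5(O[Si](C)(C)C(C)(C)C)C=C(C)[C@H]3[C@@H]5C2(C)C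
A3 | alternative 2 | (2E,5S,6E)-5-(tert-butyldimethylsilyloxy)-3,7-dimethyldeca-2,6,9-trienoyl chloride | C=CC/C(C)=C/[C@@H](O[Si](C)(C)C(C)(C)C)C/C(C)=C/C(Cl)=O
A4 | alternative 2 | (Z)-vinylketene derived from A3 | C=CC/C(C)=C/[C@@H](O[Si](C)(C)C(C)(C)C)/C=C(C)\C=C=O
A5 | alternative 2 | 7-allyl-4-(tert-butyldimethylsilyloxy)-2,7-dimethylbicyclo[3.1.1]hept-2-en-6-one | C=CC[C@@]1(C)[C@@H]2[C@@H](O[Si](C)(C)C(C)(C)C)C=C(C)[C@H]1C2=O
A6 | alternative 3 | meso-7,8-diacetyl-1,5,5-trimethylbicyclo[4.1.1]oct-3-ene | C1=CC[C@@]2(C)[C@H](C(C)=O)[C@@H](C1(C)C)[C@@H]2C(C)=O
A7 | alternative 3 | longipina-2,7-dien-1-one | C1=CC[C@@]2(C)[C@@H]3C(=O)C=C(C)[C@H]2[C@@H]3C1(C)C
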